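**Remark on the chemistry:** the descriptors of the target describe a meso compound (mirror plane through the midpoints of the C1–C2 and C3–C4 bonds of the cyclobutane), so only relative configuration has to be controlled and no enantioselective step is needed.

## Analysis of the target

The target is a fully substituted cyclobutane. C1 and C2 each carry a hydrogen and a carboxylic acid. C3 and C4 are vicinal quaternary carbons, each bearing a methyl group and, through its C6, a 4-methoxy-3-methyl-2-pyranone ring. The two pyranones are cis on one face of the four-membered ring; both methyls and both carboxyls lie on the other face. The sensitive functions are the two 2-pyranones (enol lactones and vinylogous carbonates, opened or demethylated by hydroxide and alkoxide) and the crowded, strained ring. The difficulty is twofold: two adjacent quaternary centres in a four-membered ring with the bulky heteroaryl groups cis, and carboxyl groups that must sit next to the methyls. A reagent delivering hydrogen or a proton to C1 and C2 from outside approaches over the methyls, the more open face, and so leaves the carboxyls on the pyranone face, which is the wrong one. The plan rests on three facts: C1 and C2 are the only stereocentres bearing hydrogen; that hydrogen is α to a carboxyl and exchangeable; and the two carboxyls are cis, so they can be tied into a five-membered cyclic anhydride (a 3-oxabicyclo[3.2.0]heptane-2,4-dione). C3 and C4 carry no hydrogen and keep the relationship they receive when the ring is made.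

## Retrosynthetic reasoning

**16 to 15.** The acids of 16 are paired into the cis-fused anhydride 15, in which C1 and C2 already have the target configuration. No skeletal bond is cut. The gain is a neutral hydrolysis as the last step, which cannot disturb the pyranones or the stereocentres.

**15 to 14 (pivotal disconnection).** Opening one anhydride C–O bond, and with it releasing the configuration at C1 and C2, leads to diacid 14 with undefined CH centres. The forward reaction must enolise both acyl-activated CH centres reversibly and close the only ring open to them; the face is then chosen by thermodynamics. Any other cut would require these two centres to be set kinetically, against the steric bias described above.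

**14 to 13.** The acids are masked as tert-butyl esters. These are removed by acidolysis, which a methoxypyranone tolerates. Methyl esters at these hindered positions would need aqueous base, which it does not.

**13 to 12.** The two O–CH3 bonds are cut to the 4-hydroxypyranones, so the ring-forming step can deliver the free enol.

**12 to 9 + 11.** Each pyranone is cut at C4–C5 and at O1–C2. This leaves a two-carbon enol fragment on the cyclobutane (C6, C5 and the ring oxygen, present in 9 as the silyl enol ether of a methyl ketone) and the three-carbon bis-electrophile 11 (C2, C3 with its methyl, C4). Both fragments are at the oxidation level of the ring, so no redox adjustment is needed and both bonds of each ring form in one operation. The quaternary carbon leaves the ketone only one direction of enolisation.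

**9 to 8.** The silyl enol ethers come from the two acetyl groups of 8 by kinetic enolisation with immediate trapping, which keeps the 1,4-diketone from condensing with itself.

**8 to 7.** The C–H bonds at C1 and C2 are removed to give cyclobutene 7. The reduction is placed here and not after the pyranones exist for two reasons. At this stage ketones and esters are the only other functions. A cyclobutene flanked by two pyranone-bearing carbons would have to be reduced in competition with two reducible heterocycles and would be liable to thermal electrocyclic opening. The face that receives hydrogen does not matter, because C1 and C2 are reset later.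

**7 to 6.** The two acetyl carbonyls are rejoined into one tetrasubstituted C=C bond, which regenerates a second four-membered ring and gives the bicyclo[2.2.0]hexadiene 6. The gain is stereochemical: C3 and C4 become bridgeheads and their cis relationship becomes a ring-fusion necessity. The forward cleavage must pick the electron-rich tetraalkyl alkene and leave the diester-substituted one.

**6 to 5 to 4.** The tert-butyl esters are traced to the methyl esters of 4 through diacid 5. The ring-forming step that makes 4 uses a strong Lewis acid that tert-butyl esters would not survive, so the exchange follows it.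

**4 to 1 + 2 (via 3).** The two bonds from the bridgeheads to the ester-bearing alkene carbons are cut. This gives the cyclobutadiene equivalent 3 and alkyne 2; 3 is the Lewis-acid-induced dimer of 1. One operation creates the quaternary–quaternary bond, both methyl groups and both carboxyl carbons from C4 feedstocks.

**11 to 10.** The bis-electrophile is the dichloride of the commercial diacid 10.

## Alternatives that were turned down

**Alternative 1:** Both pyranones are cut between C5 and C6, taking the quaternary carbons back to formyl groups in cis-dialdehyde A2 and the other five carbons of each ring to keto ester A3.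
- Forward key step: the dianion of A3 adds twice through its terminal carbon to A2, giving the bis(δ-hydroxy-β-keto ester) A1. Oxidation of both carbinols, lactonisation and O-methylation follow.
- For: it is two-directional and convergent; the aldehydes cannot enolise and are the most electrophilic carbonyls present; no acid chloride is involved.
- Against: after the first addition the new alkoxide sits 1,4 to the remaining aldehyde and can close a five-membered lactol, hiding it from the second addition. The excess of strongly basic dianion meets two ester α-CH centres. A1 needs two oxidations next to an acidic β-keto ester before the rings can close. A2 is written with C1 and C2 already correct, which this plan does not itself achieve.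
- Comparison: the C–C bond formation of alternative 1 is at least as dependable as the annulation used here and avoids the acid it releases. The chosen route instead enters at the methyl ketone level, finishes each pyranone in one annulation plus one methylation, and leaves C1/C2 to the one step designed for them.

**Alternative 2:** The C1–C2 bond of the cyclobutane is traced to a ring contraction of the five-membered diazo keto ester A5.
- Forward key step: irradiation in an alcohol expels the diazo nitrogen, the ester-bearing ring carbon shifts to the carbene centre, and the ketene is trapped as an ester, giving A4.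
- For: this contraction is among the most dependable routes to crowded cyclobutanes. The cis quaternary pair would come from a concerted cycloaddition. No strained, acid- and heat-sensitive bicyclic diene is handled, and the ring arrives saturated, so no hindered hydrogenation is needed. On these points it is stronger than the chosen route.
- Against: the quaternary carbons emerge with one-carbon silyloxymethyl arms. Each must be deprotected, oxidised and extended by the rest of the pyranone chain, which adds the whole endgame of alternative 1. The new CH centre forms unselectively, so an epimerising closure like step 11 is still required.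
- Comparison: the chosen route reaches, in a cycloaddition and an ozonolysis, a cyclobutane whose quaternary carbons already carry two-carbon arms at the ketone level. Step economy is what it offers in exchange for handling 4 to 7.

**Alternative 3:** The C3–C4 quaternary–quaternary bond is opened to the 1,3-diene of anhydride A7.
- Forward key step: photochemical disrotatory 4π closure gives bicyclic anhydride A6, with the anhydride anti to the new cyclobutene.
- For: this sets C1 and C2 relative to the methyl groups kinetically and stereospecifically in the ring-forming event and keeps them locked in the anhydride. That is the relationship step 11 must obtain by equilibration, and here alternative 3 is clearly stronger.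
- Against: the cyclobutene of A6 is CH=CH, so its cleavage gives formyl arms, not acetyl arms. The pyranones then need the longer aldol and oxidation sequence of alternative 1, whose strong base is incompatible with an anhydride. Once the anhydride is opened to esters the CH centres are exposed to that base, and the kinetic advantage is lost. A7 is a cyclohexa-1,3-diene that can aromatise or open photochemically to a triene.
- Comparison: the chosen route gives up the kinetic stereocontrol. In return it has acetyl groups on the quaternary carbons from the start and all skeletal carbons in place after four bond-forming operations.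

Key step: step 11

## Route

Step 1
Reactants: 1 but-2-yne; 2 dimethyl acetylenedicarboxylate
Product: 4 dimethyl 1,4,5,6-tetramethylbicyclo[2.2.0]hexa-2,5-diene-2,3-dicarboxylate, via tetramethylcyclobutadiene–AlCl3 σ-complex 3 (not isolated)
Conditions: AlCl3 (1 equiv), 1 (2 equiv), CH2Cl2, 0 °C; then 2, 0 °C; then DMSO, 0 °C; ice water
Reagents that add atoms: none
Why: AlCl3 couples two molecules of 1 to the σ-bonded cyclobutadiene complex 3, which adds the electron-poor alkyne 2 across one ring double bond (cyclobutadiene–alkyne cycloaddition, the classical Dewar benzene synthesis), and DMSO then strips the aluminium. The two methyl-bearing bridgeheads can only be cis-fused, and this fusion later fixes the two quaternary carbons of the cyclobutane cis.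

Step 2
Reactants: 4 dimethyl 1,4,5,6-tetramethylbicyclo[2.2.0]hexa-2,5-diene-2,3-dicarboxylate
Product: 5 1,4,5,6-tetramethylbicyclo[2.2.0]hexa-2,5-diene-2,3-dicarboxylic acid
Conditions: KOH, MeOH/H2O, 20 °C; then cold aq. KHSO4 to pH 3, extract at 0 °C
Reagents that add atoms: potassium hydroxide, [K+].[OH-]
Why: Saponification (BAc2) of two conjugated methyl esters; the strained diene has no base-sensitive site and no epimerisable centre. Cold bisulfate is used for acidification because the electron-rich C5=C6 bond of a Dewar benzene is its acid-sensitive part.

Step 3
Reactants: 5 1,4,5,6-tetramethylbicyclo[2.2.0]hexa-2,5-diene-2,3-dicarboxylic acid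
Product: 6 di-tert-butyl 1,4,5,6-tetramethylbicyclo[2.2.0]hexa-2,5-diene-2,3-dicarboxylate
Conditions: O-tert-butyl-N,N′-diisopropylisourea (4 equiv), CH2Cl2, 20 °C; filter off the urea
Reagents that add atoms: O-tert-butyl-N,N′-diisopropylisourea, CC(C)N=C(OC(C)(C)C)NC(C)C
Why: O-Alkylisourea esterification: the acid protonates the isourea and the carboxylate takes up the tert-butyl group, so no strong acid or dehydrating agent meets the Dewar benzene. tert-Butyl esters are chosen because they are removed at the end by acidolysis, which a 4-methoxy-2-pyranone survives and saponification would not allow.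

Step 4
Reactants: 6 di-tert-butyl 1,4,5,6-tetramethylbicyclo[2.2.0]hexa-2,5-diene-2,3-dicarboxylate
Product: 7 di-tert-butyl cis-3,4-diacetyl-3,4-dimethylcyclobut-1-ene-1,2-dicarboxylate
Conditions: O3 (1 equiv, indicator endpoint), CH2Cl2/MeOH, −78 °C; Me2S, −78 → 20 °C; keep below 25 °C
Reagents that add atoms: ozone, [O-][O+]=O
Why: Ozone is electrophilic and attacks the tetraalkyl-substituted C5=C6 bond far faster than the diester-substituted C2=C3 bond (chemoselective ozonolysis with reductive work-up). Cleavage turns the bridgeheads into vicinal quaternary carbons, each with a methyl and an acetyl group, the acetyls necessarily cis.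

Step 5
Reactants: 7 di-tert-butyl cis-3,4-diacetyl-3,4-dimethylcyclobut-1-ene-1,2-dicarboxylate
Product: 8 di-tert-butyl 3,4-diacetyl-3,4-dimethylcyclobutane-1,2-dicarboxylate (acetyl groups cis; C1 and C2 as formed)
Conditions: H2 (4 atm), 10% Pd/C, EtOAc, 20 °C
Reagents that add atoms: none
Why: Heterogeneous hydrogenation of a strained, electron-poor cyclobutene; ketones and tert-butyl esters are inert to Pd/C. Syn addition gives cis esters on one face or the other, which does not matter because C1 and C2 are reset in step 11. The alkene is removed here because 7 is the last intermediate with nothing else reducible and the one whose cyclobutene is least prone to electrocyclic opening.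

Step 6
Reactants: 8 di-tert-butyl 3,4-diacetyl-3,4-dimethylcyclobutane-1,2-dicarboxylate
Product: 9 di-tert-butyl 3,4-dimethyl-3,4-bis[1-(trimethylsilyloxy)ethenyl]cyclobutane-1,2-dicarboxylate
Conditions: TMSCl (6 equiv, present from the start), LDA (2.4 equiv), THF, −78 °C; Et3N, pentane, filter, concentrate
Reagents that add atoms: chlorotrimethylsilane, C[Si](C)(C)Cl
Why: Kinetic deprotonation with in situ silylation (internal quench): each acetyl has only its methyl protons, because its other α-carbon is quaternary, so the enol ether regiochemistry is unambiguous. Trapping each enolate as it forms prevents the intramolecular aldol open to a 1,4-diketone, and the hindered ester α-protons are removed much more slowly.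

Step 7
Reactants: 10 methylmalonic acid
Product: 11 methylmalonyl dichloride
Conditions: SOCl2 (excess), 50 °C; distil under reduced pressure
Reagents that add atoms: thionyl chloride, O=S(Cl)Cl
Why: Standard conversion of a malonic acid into its dichloride with thionyl chloride; the product is distilled and used fresh.

Step 8
Reactants: 9 di-tert-butyl 3,4-dimethyl-3,4-bis[1-(trimethylsilyloxy)ethenyl]cyclobutane-1,2-dicarboxylate; 11 methylmalonyl dichloride
Product: 12 di-tert-butyl 3,4-bis(4-hydroxy-3-methyl-2-oxo-2H-pyran-6-yl)-3,4-dimethylcyclobutane-1,2-dicarboxylate
Conditions: 11 (2.4 equiv), Et2O, −78 → 20 °C, N2 sweep; aq. work-up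
Reagents that add atoms: none
Why: Pyranone annulation of a silyl enol ether with a malonyl dichloride: C-acylation at the enol ether CH2, then closure of the enol oxygen onto the second acid chloride (6-exo-trig lactonisation) and tautomerisation to the 4-hydroxy-2-pyranone. The methyl of 11 becomes the C3 methyl and the quaternary carbon ends up on pyranone C6, since the enol ether allows no other mode.

Step 9
Reactants: 12 di-tert-butyl 3,4-bis(4-hydroxy-3-methyl-2-oxo-2H-pyran-6-yl)-3,4-dimethylcyclobutane-1,2-dicarboxylate
Product: 13 di-tert-butyl 3,4-bis(4-methoxy-3-methyl-2-oxo-2H-pyran-6-yl)-3,4-dimethylcyclobutane-1,2-dicarboxylate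
Conditions: Me2SO4 (2.5 equiv), K2CO3, acetone, 20–40 °C
Reagents that add atoms: dimethyl sulfate, COS(=O)(=O)OC
Why: O-Alkylation of the 4-hydroxy-2-pyranone anion with dimethyl sulfate and carbonate, which for 5-unsubstituted rings normally gives the 4-methoxy-2-pyranone and not the 2-methoxy-4-pyranone. Carbonate is too weak to touch the ester α-CH or the lactone.

Step 10
Reactants: 13 di-tert-butyl 3,4-bis(4-methoxy-3-methyl-2-oxo-2H-pyran-6-yl)-3,4-dimethylcyclobutane-1,2-dicarboxylate
Product: 14 3,4-bis(4-methoxy-3-methyl-2-oxo-2H-pyran-6-yl)-3,4-dimethylcyclobutane-1,2-dicarboxylic acid (pyranonyl groups cis; C1/C2 epimers mixed)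
Conditions: TFA/CH2Cl2 (1:3), 20 °C; evaporate
Reagents that add atoms: none
Why: Acidolysis of tert-butyl esters by the E1 pathway with loss of isobutene; the methoxypyranones are stable to anhydrous trifluoroacetic acid. The diacid is obtained as whatever mixture of C1/C2 epimers the earlier steps produced.

Step 11
Reactants: 14 3,4-bis(4-methoxy-3-methyl-2-oxo-2H-pyran-6-yl)-3,4-dimethylcyclobutane-1,2-dicarboxylic acid
Product: 15 6,7-bis(4-methoxy-3-methyl-2-oxo-2H-pyran-6-yl)-6,7-dimethyl-3-oxabicyclo[3.2.0]heptane-2,4-dione (cis-fused; anhydride ring cis to both methyl groups)
Conditions: Ac2O, NaOAc (anhydrous, 0.5 equiv), 130 °C; evaporate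
Reagents that add atoms: none
Why: Acetic anhydride converts both carboxyl groups into mixed anhydrides, whose α-C–H bonds are enolised reversibly by acetate at 130 °C, so each CH centre is scrambled while the hydrogen-free quaternary carbons cannot change. Only a cis pair of acyl groups can cyclise: the carboxylate oxygen of one arm attacks the activated carbonyl of the other in a 5-exo-trig acyl substitution, whereas the trans pair would need a trans-fused bicyclo[3.2.0] ring that is too strained to form. Ring closure therefore drains the equilibrating mixture into the two cis-fused anhydrides, which interconvert under the same conditions by acetate-induced reopening and renewed enolisation. The closest known reaction type is the conversion of trans or stereochemically mixed cyclobutane-1,2-dicarboxylic acids of the truxinic family into cis anhydrides in hot acetic anhydride. Both new stereocentres (C1 and C2 of the cyclobutane) are set under thermodynamic control: their mutual cis relation is dictated by the ring fusion and their face by the substituents on the quaternary carbons. The selectivity needed is facial, the anhydride ring having to end on the methyl face. In that isomer each acyl carbon is eclipsed only by a methyl group and the two stacked pyranones lie next to hydrogen, whereas in the other each pyranone, already pressed against its neighbour, would also be eclipsed by an acyl carbon; the former is expected to be more stable, but the size of the preference is not known in advance.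

Step 12
Reactants: 15 6,7-bis(4-methoxy-3-methyl-2-oxo-2H-pyran-6-yl)-6,7-dimethyl-3-oxabicyclo[3.2.0]heptane-2,4-dione
Product: 16 3,4-bis(4-methoxy-3-methyl-2-oxo-2H-pyran-6-yl)-3,4-dimethylcyclobutane-1,2-dicarboxylic acid (carboxyl groups cis to each other and to both methyls; pyranonyl groups cis on the opposite face; meso)
Conditions: H2O/THF, 50 °C
Reagents that add atoms: water, O
Why: Hydrolysis of a strained cis-fused succinic-type anhydride by water without base, so neither the pyranones nor the freshly set C1/C2 centres are put at risk. Attack at either carbonyl gives the same meso diacid.

## Compound list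

1 | but-2-yne | CC#CC | starting material
2 | dimethyl acetylenedicarboxylate | COC(=O)C#CC(=O)OC | starting material
3 | tetramethylcyclobutadiene–AlCl3 σ-complex (1,2,3,4-tetramethylcyclobutenylium-4-yl trichloroaluminate zwitterion) | C[C+]1C(C)=C(C)C1(C)[Al-](Cl)(Cl)Cl | intermediate (not isolated)
4 | dimethyl 1,4,5,6-tetramethylbicyclo[2.2.0]hexa-2,5-diene-2,3-dicarboxylate (cis-fused) | COC(=O)C1=C(C(=O)OC)[C@]2(C)C(C)=C(C)[C@]12C | intermediate
5 | 1,4,5,6-tetramethylbicyclo[2.2.0]hexa-2,5-diene-2,3-dicarboxylic acid (cis-fused) | OC(=O)C1=C(C(=O)O)[C@]2(C)C(C)=C(C)[C@]12C | intermediate
6 | di-tert-butyl 1,4,5,6-tetramethylbicyclo[2.2.0]hexa-2,5-diene-2,3-dicarboxylate (cis-fused) | CC(C)(C)OC(=O)C1=C(C(=O)OC(C)(C)C)[C@]2(C)C(C)=C(C)[C@]12C | intermediate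
7 | di-tert-butyl cis-3,4-diacetyl-3,4-dimethylcyclobut-1-ene-1,2-dicarboxylate | CC(C)(C)OC(=O)C1=C(C(=O)OC(C)(C)C)[C@](C)(C(C)=O)[C@]1(C)C(C)=O | intermediate
8 | di-tert-butyl 3,4-diacetyl-3,4-dimethylcyclobutane-1,2-dicarboxylate (acetyls cis; C1/C2 not controlled) | CC(C)(C)OC(=O)C1C(C(=O)OC(C)(C)C)[C@](C)(C(C)=O)[C@]1(C)C(C)=O | intermediate
9 | di-tert-butyl 3,4-dimethyl-3,4-bis[1-(trimethylsilyloxy)ethenyl]cyclobutane-1,2-dicarboxylate (enol ether arms cis; C1/C2 not controlled) | CC(C)(C)OC(=O)C1C(C(=O)OC(C)(C)C)[C@](C)(C(=C)O[Si](C)(C)C)[C@]1(C)C(=C)O[Si](C)(C)C | intermediate
10 | methylmalonic acid | CC(C(=O)O)C(=O)O | starting material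
11 | methylmalonyl dichloride | CC(C(=O)Cl)C(=O)Cl | intermediate
12 | di-tert-butyl 3,4-bis(4-hydroxy-3-methyl-2-oxo-2H-pyran-6-yl)-3,4-dimethylcyclobutane-1,2-dicarboxylate (pyranonyls cis; C1/C2 not controlled) | Oc1cc([C@@]2(C)C(C(=O)OC(C)(C)C)C(C(=O)OC(C)(C)C)[C@@]2(C)c2cc(O)c(C)c(=O)o2)oc(=O)c1C | intermediate
13 | di-tert-butyl 3,4-bis(4-methoxy-3-methyl-2-oxo-2H-pyran-6-yl)-3,4-dimethylcyclobutane-1,2-dicarboxylate (pyranonyls cis; C1/C2 not controlled) | COc1cc([C@@]2(C)C(C(=O)OC(C)(C)C)C(C(=O)OC(C)(C)C)[C@@]2(C)c2cc(OC)c(C)c(=O)o2)oc(=O)c1C | intermediate
14 | 3,4-bis(4-methoxy-3-methyl-2-oxo-2H-pyran-6-yl)-3,4-dimethylcyclobutane-1,2-dicarboxylic acid (pyranonyls cis; C1/C2 epimers mixed) | COc1cc([C@@]2(C)C(C(=O)O)C(C(=O)O)[C@@]2(C)c2cc(OC)c(C)c(=O)o2)oc(=O)c1C | intermediate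
15 | 6,7-bis(4-methoxy-3-methyl-2-oxo-2H-pyran-6-yl)-6,7-dimethyl-3-oxabicyclo[3.2.0]heptane-2,4-dione (cis-fused; anhydride cis to both methyls, trans to both pyranonyls) | COc1cc([C@@]2(C)[C@@H]3C(=O)OC(=O)[C@@H]3[C@@]2(C)c2cc(OC)c(C)c(=O)o2)oc(=O)c1C | intermediate
16 | 3,4-bis(4-methoxy-3-methyl-2-oxo-2H-pyran-6-yl)-3,4-dimethylcyclobutane-1,2-dicarboxylic acid (carboxyls cis to each other and to both methyls; pyranonyls cis on the other face; meso) | COc1cc([C@@]2(C)[C@H](C(=O)O)[C@H](C(=O)O)[C@@]2(C)c2cc(OC)c(C)c(=O)o2)oc(=O)c1C | target

## Step count and least certain steps

Total: 12 steps. Longest linear sequence: 11 steps (steps 1–6 and 8–12); step 7 is a one-step side branch.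

**Step 11 (key step).** Three things can go wrong.
- The thermodynamic bias between the two cis-fused anhydrides may be too small, since it rests on a steric argument only.
- Epimerisation of two hindered centres may be incomplete, leaving the kinetically formed pyranone-face closure.
- The four-membered ring may fragment from the enolised acyl unit by retro-Michael opening of the C3–C4 bond, with the pyranone-stabilised carbanion as leaving group. This is disfavoured because the breaking ring bond is nearly orthogonal to the enol π system, but it is helped by strain release and temperature.

The fallback sets C1 and C2 kinetically by substrate direction and needs no enolisation. It sets out from 7. Homogeneous hydrogenation with [Ir(cod)(PCy3)(py)]PF6 and H2 in CH2Cl2 lets the ketone oxygens bind the metal and deliver hydrogen to the acetyl face (carbonyl-directed hydrogenation). This should give the all-cis methyl-face diester F1, with both ester groups cis to each other and to both methyls. F1 is taken through the operations of steps 6, 8 and 9 unchanged, none of which should enolise an ester α-CH appreciably. These give the bis(silyl enol ether) F2, the bis(4-hydroxypyranone) F3 and the bis(4-methoxypyranone) di-tert-butyl ester F4. Acidolysis of F4 under the conditions of step 10 releases the target directly, so the fallback returns to the route at 16.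

**Step 8.** The hydrogen chloride released may cause premature loss of tert-butyl ester groups, and crowding may stall the second annulation or divert it to O-acylation. The fallback separates C–C bond formation from lactonisation and releases no hydrogen chloride. It sets out from 9. C-acylation with methyl 3-chloro-2-methyl-3-oxopropanoate under ZnCl2 in Et2O/CH2Cl2 (Lewis-acid-promoted acylation of silyl enol ethers to β-diketones) gives the bis(3,5-dioxo ester) F5. DBU in toluene at 80 °C then closes both lactones with loss of methanol, and the fallback returns at 12.

**Step 5.** Hydrogen uptake may be slow at a tetrasubstituted double bond flanked by two quaternary carbons, and thermal conrotatory opening of the cyclobutene competes if the mixture is warmed to compensate. The fallback replaces surface hydrogenation by electron transfer, which is insensitive to steric shielding: SmI2 in THF/MeOH at −78 → 0 °C reduces the 1,2-diester-substituted alkene much faster than dialkyl ketones. It sets out from 7, returns at 8, and makes no new compound (F0).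

**Step 2.** Acid-catalysed valence isomerisation (aromatisation) of the Dewar benzene may occur while the free diacid is liberated and handled. The fallback avoids the free acid: direct transesterification of 4 with KOtBu in tert-butyl acetate at 0–20 °C, the methoxide being scavenged by the solvent ester. It sets out from 4, returns at 6, and makes no new compound (F0).

## Further compounds

F1 | step 11 | di-tert-butyl 3,4-diacetyl-3,4-dimethylcyclobutane-1,2-dicarboxylate, ester groups cis to each other and to both methyl groups, acetyl groups cis on the other face | CC(C)(C)OC(=O)[C@H]1[C@@H](C(=O)OC(C)(C)C)[C@](C)(C(C)=O)[C@]1(C)C(C)=O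
F2 | step 11 | di-tert-butyl 3,4-dimethyl-3,4-bis[1-(trimethylsilyloxy)ethenyl]cyclobutane-1,2-dicarboxylate, ester groups cis to each other and to both methyl groups | CC(C)(C)OC(=O)[C@H]1[C@@H](C(=O)OC(C)(C)C)[C@](C)(C(=C)O[Si](C)(C)C)[C@]1(C)C(=C)O[Si](C)(C)C
F3 | step 11 | di-tert-butyl 3,4-bis(4-hydroxy-3-methyl-2-oxo-2H-pyran-6-yl)-3,4-dimethylcyclobutane-1,2-dicarboxylate, ester groups cis to each other and to both methyl groups | Oc1cc([C@@]2(C)[C@H](C(=O)OC(C)(C)C)[C@H](C(=O)OC(C)(C)C)[C@@]2(C)c2cc(O)c(C)c(=O)o2)oc(=O)c1C
F4 | step 11 | di-tert-butyl 3,4-bis(4-methoxy-3-methyl-2-oxo-2H-pyran-6-yl)-3,4-dimethylcyclobutane-1,2-dicarboxylate, ester groups cis to each other and to both methyl groups | COc1cc([C@@]2(C)[C@H](C(=O)OC(C)(C)C)[C@H](C(=O)OC(C)(C)C)[C@@]2(C)c2cc(OC)c(C)c(=O)o2)oc(=O)c1C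
F5 | step 8 | di-tert-butyl 3,4-bis(5-methoxy-4-methyl-3,5-dioxopentanoyl)-3,4-dimethylcyclobutane-1,2-dicarboxylate (acyl arms cis; C1/C2 not controlled) | CC(C)(C)OC(=O)C1C(C(=O)OC(C)(C)C)[C@](C)(C(=O)CC(=O)C(C)C(=O)OC)[C@]1(C)C(=O)CC(=O)C(C)C(=O)OC
F0 | step 5 | none | none
F0 | step 2 | none | none
A1 | alternative 1 | di-tert-butyl 3,4-bis(1-hydroxy-6-methoxy-5-methyl-4,6-dioxohexyl)-3,4-dimethylcyclobutane-1,2-dicarboxylate, carbinol centres mixed | COC(=O)C(C)C(=O)CC(O)[C@@]1(C)[C@H](C(=O)OC(C)(C)C)[C@H](C(=O)OC(C)(C)C)[C@@]1(C)C(O)CC(=O)C(C)C(=O)OC
A2 | alternative 1 | di-tert-butyl 3,4-diformyl-3,4-dimethylcyclobutane-1,2-dicarboxylate, formyl groups cis, ester groups cis on the methyl face | O=C[C@@]1(C)[C@H](C(=O)OC(C)(C)C)[C@H](C(=O)OC(C)(C)C)[C@@]1(C)C=O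
A3 | alternative 1 | methyl 2-methyl-3-oxobutanoate | COC(=O)C(C)C(C)=O
A4 | alternative 2 | dimethyl 3,4-dimethyl-3,4-bis(tert-butyldimethylsilyloxymethyl)cyclobutane-1,2-dicarboxylate, new CH centre mixed | COC(=O)C1[C@H](C(=O)OC)[C@@](C)(CO[Si](C)(C)C(C)(C)C)[C@@]1(C)CO[Si](C)(C)C(C)(C)C
A5 | alternative 2 | methyl 3-diazo-4,5-bis(tert-butyldimethylsilyloxymethyl)-4,5-dimethyl-2-oxocyclopentane-1-carboxylate, silyloxymethyl groups cis | COC(=O)[C@@H]1C(=O)C(=[N+]=[N-])[C@@](C)(CO[Si](C)(C)C(C)(C)C)[C@@]1(C)CO[Si](C)(C)C(C)(C)C
A6 | alternative 3 | 1,4-dimethylbicyclo[2.2.0]hex-5-ene-2,3-dicarboxylic anhydride, anhydride anti to the cyclobutene | C[C@@]12C=C[C@]1(C)[C@H]3C(=O)OC(=O)[C@@H]23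
A7 | alternative 3 | cis-3,6-dimethyl-1,2-dihydrophthalic anhydride | CC1=CC=C(C)[C@H]2C(=O)OC(=O)[C@@H]12
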